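**Plan**

- Retrosynthesis: the 5-OH is traced back to a 5-OMe (peri ether cleavage last) and the 4'-OMe to a 4'-OH. Ring B is then cut at C1'–C2' and C5'–C6', leaving the 2-ethynylchromone 11 and the silyloxy ketene-acetal diene 13.
- Enabling feature: ring B is a resorcinol dimethyl ether (2'-OMe and 4'-OMe, meta to each other) bound through C1' to C2 of the chromone. A 1,1-dimethoxy-3-silyloxybutadiene leaves exactly this pattern on the internal carbon of an acceptor alkyne after loss of methanol.
- Further cuts: the alkyne goes back to the 2-methyl group via the 2-carbaldehyde, ring C is opened at O1–C2 and C2–C3 (Kostanecki–Robinson acylation), and the aryl ketone at its aryl–CO bond (Friedel–Crafts).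
- Forward order: ring A is bought as 1,2,3,5-tetramethoxybenzene, ring C is closed in step 2, ring B is built last in step 6, and steps 7 and 8 adjust the O-substituents.
- Stereochemistry: the target has no stereocentre and no stereogenic double bond. Only regiochemistry has to be controlled (ortho-demethylation in step 1, orientation of the cycloaddition in step 6, peri-demethylation in step 8).

Key step: step 6

Assumption: 4,4-dimethoxybut-3-en-2-one (12) is treated as a purchasable, moisture-sensitive ketene acetal that is distilled before use.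

**Route**

Step 1
Reactants: 1 1,2,3,5-tetramethoxybenzene; 2 methoxyacetyl chloride
Product: 4 1-(2-hydroxy-3,4,6-trimethoxyphenyl)-2-methoxyethan-1-one, via tetramethoxyaryl ketone 3 (not isolated)
Conditions: AlCl3 (3 equiv), Et2O, 0 °C to rt; then ice, 1 M HCl
Reagents that add atoms: none
Why: Friedel–Crafts acylation occurs at one of the two equivalent free positions of 1, and AlCl3 chelated between the new carbonyl and the ortho methoxy group that is buttressed by a second methoxy neighbour should cleave that ether selectively (chelation-assisted ortho-demethylation), the usual behaviour of this tetramethoxybenzene on acylation.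

Step 2
Reactants: 4 1-(2-hydroxy-3,4,6-trimethoxyphenyl)-2-methoxyethan-1-one
Product: 7 3,5,7,8-tetramethoxy-2-methyl-4H-chromen-4-one, via aryl acetate 5 (not isolated), via 1,3-diketone 6 (not isolated)
Conditions: Ac2O, NaOAc, 175 °C
Reagents that add atoms: acetic anhydride, CC(=O)OC(C)=O
Why: Kostanecki–Robinson acylation, in which the phenol is acetylated, the acetyl group shifts to the methoxy-bearing α-carbon under acetate catalysis (Baker–Venkataraman-type acyl transfer) and the 1,3-diketone cyclodehydrates to close ring C as a six-membered pyranone; ω-methoxy-2-hydroxyacetophenones are known to give 3-methoxy-2-methylchromones this way.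

Step 3
Reactants: 7 3,5,7,8-tetramethoxy-2-methyl-4H-chromen-4-one
Product: 8 3,5,7,8-tetramethoxy-4-oxo-4H-chromene-2-carbaldehyde
Conditions: SeO2, xylene, 140 °C
Reagents that add atoms: selenium dioxide, O=[Se]=O
Why: Riley oxidation; the 2-methyl group is vinylogously activated by the C4 carbonyl through C2=C3, so SeO2 should oxidise it to the aldehyde as with other 2-methylchromones, while the aryl and enol methyl ethers are inert.

Step 4
Reactants: 8 3,5,7,8-tetramethoxy-4-oxo-4H-chromene-2-carbaldehyde
Product: 11 2-ethynyl-3,5,7,8-tetramethoxy-4H-chromen-4-one, via lithium alkoxide adduct 9 (not isolated), via diazoalkene 10 (not isolated)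
Conditions: Me3SiCHN2, LiN(iPr)2, THF, −78 °C to rt; then H2O
Reagents that add atoms: trimethylsilyldiazomethane, C[Si](C)(C)C=[N+]=[N-]
Why: Colvin rearrangement (a Seyferth–Gilbert-type one-carbon homologation), in which lithiated trimethylsilyldiazomethane adds at −78 °C to the aldehyde as the most electrophilic carbonyl, Peterson-type loss of LiOSiMe3 gives the diazoalkene, and N2 loss with a 1,2-hydrogen shift of the alkylidene carbene gives the terminal alkyne with no methoxide present that could add to C2 or to the activated alkyne.

Step 5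
Reactants: 12 4,4-dimethoxybut-3-en-2-one
Product: 13 1,1-dimethoxy-3-(trimethylsilyloxy)buta-1,3-diene
Conditions: Me3SiCl, Et3N, ZnCl2 (cat.), benzene, 40 °C; distilled and used fresh
Reagents that add atoms: chlorotrimethylsilane, C[Si](C)(C)Cl
Why: Silyl enol ether formation under Danishefsky-diene conditions; the methyl ketone is enolised by Et3N with ZnCl2 assistance and trapped on oxygen by Me3SiCl, turning the cross-conjugated enone into the 1,3-diene.

Step 6
Reactants: 11 2-ethynyl-3,5,7,8-tetramethoxy-4H-chromen-4-one; 13 1,1-dimethoxy-3-(trimethylsilyloxy)buta-1,3-diene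
Product: 16 2-(4-hydroxy-2-methoxyphenyl)-3,5,7,8-tetramethoxy-4H-chromen-4-one, via cyclohexadiene cycloadduct 14 (not isolated), via aryl silyl ether 15 (not isolated)
Conditions: 13 (3 equiv), toluene, 90–110 °C; then 1 M HCl, THF, rt
Reagents that add atoms: none
Why: Proposed new method: the alkyne of 11 is the δ-terminus of a vinylogous ynone (C4=O, C3=C2, C≡C), so its LUMO coefficient is largest at the terminal carbon, while the HOMO of diene 13, raised by two methoxy groups and the silyloxy group, is largest at the unsubstituted CH2 terminus; a concerted but strongly asynchronous normal-demand Diels–Alder addition (the Mukaiyama–Michael/ring-closure extreme leads to the same adduct) should therefore join the CH2 terminus to the alkyne CH (C5'–C6') and the ketene-acetal carbon to the internal alkyne carbon (C1'–C2'). The closest known reaction type is the Diels–Alder/alcohol-elimination benzannulation of 1,1-dialkoxy-3-silyloxybutadienes with propiolates and ethynyl ketones, which gives 4-hydroxy-2-alkoxyaryl carbonyl compounds; an alkyne activated only through a chromone C2=C3 bond has not been used in it. Ring B closes by an intermolecular [4+2] cycloaddition that makes both ring bonds in one event, and the 1,4-cyclohexadiene 14 then aromatises by 1,4-loss of methanol from the acetal carbon and the doubly allylic CH2, driven by the aromatic sextet. No stereocentre is formed or needed. The step needs regioselectivity (OMe ortho and O-silyl para to C2) and chemoselectivity for the alkyne over C2=C3; the first follows from the matched polarisation described, the second from the fully substituted, methoxy-bearing C2=C3 bond being a hindered and poor dienophile. Dilute acid in the work-up completes the methanol loss if needed and cleaves the aryl silyl ether 15 to the phenol 16.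

Step 7
Reactants: 16 2-(4-hydroxy-2-methoxyphenyl)-3,5,7,8-tetramethoxy-4H-chromen-4-one
Product: 17 2-(2,4-dimethoxyphenyl)-3,5,7,8-tetramethoxy-4H-chromen-4-one
Conditions: MeI, K2CO3, acetone, reflux
Reagents that add atoms: iodomethane, CI
Why: Williamson etherification; the 4'-phenol is the only acidic OH, its phenoxide is methylated by MeI, and nothing else in 16 should react with K2CO3 in acetone.

Step 8
Reactants: 17 2-(2,4-dimethoxyphenyl)-3,5,7,8-tetramethoxy-4H-chromen-4-one
Product: 19 5-hydroxy-3,7,8,2',4'-pentamethoxyflavone, via dichloroboron chelate 18 (not isolated)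
Conditions: BCl3 (2 equiv), CH2Cl2, −78 to 0 °C; then H2O
Reagents that add atoms: none
Why: Chelation-controlled Lewis-acid ether cleavage; BCl3 bridges the C4 carbonyl and the peri 5-methoxy oxygen in a six-membered chelate and chloride removes that methyl group, whereas the 3-methoxy group could only form a five-membered chelate and the other four ethers are not chelated, which is the known basis of selective 5-O-demethylation in polymethoxyflavones.

**Compound list**

1 | 1,2,3,5-tetramethoxybenzene | COc1cc(OC)c(OC)c(OC)c1 | starting material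
2 | methoxyacetyl chloride | COCC(=O)Cl | starting material
3 | 2-methoxy-1-(2,3,4,6-tetramethoxyphenyl)ethan-1-one | COCC(=O)c1c(OC)cc(OC)c(OC)c1OC | intermediate (not isolated)
4 | 1-(2-hydroxy-3,4,6-trimethoxyphenyl)-2-methoxyethan-1-one | COCC(=O)c1c(OC)cc(OC)c(OC)c1O | intermediate
5 | 3,5,6-trimethoxy-2-(methoxyacetyl)phenyl acetate | COCC(=O)c1c(OC)cc(OC)c(OC)c1OC(C)=O | intermediate (not isolated)
6 | 1-(2-hydroxy-3,4,6-trimethoxyphenyl)-2-methoxybutane-1,3-dione (racemic at C2, enolisable) | COC(C(C)=O)C(=O)c1c(OC)cc(OC)c(OC)c1O | intermediate (not isolated)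
7 | 3,5,7,8-tetramethoxy-2-methyl-4H-chromen-4-one | Cc1oc2c(OC)c(OC)cc(OC)c2c(=O)c1OC | intermediate
8 | 3,5,7,8-tetramethoxy-4-oxo-4H-chromene-2-carbaldehyde | O=Cc1oc2c(OC)c(OC)cc(OC)c2c(=O)c1OC | intermediate
9 | lithium 2-diazo-1-(3,5,7,8-tetramethoxy-4-oxo-4H-chromen-2-yl)-2-(trimethylsilyl)ethan-1-olate (racemic) | [Li+].[O-]C(C(=[N+]=[N-])[Si](C)(C)C)c1oc2c(OC)c(OC)cc(OC)c2c(=O)c1OC | intermediate (not isolated)
10 | 2-(2-diazoethenyl)-3,5,7,8-tetramethoxy-4H-chromen-4-one | [N-]=[N+]=C=Cc1oc2c(OC)c(OC)cc(OC)c2c(=O)c1OC | intermediate (not isolated)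
11 | 2-ethynyl-3,5,7,8-tetramethoxy-4H-chromen-4-one | C#Cc1oc2c(OC)c(OC)cc(OC)c2c(=O)c1OC | intermediate
12 | 4,4-dimethoxybut-3-en-2-one | COC(OC)=CC(C)=O | starting material
13 | 1,1-dimethoxy-3-(trimethylsilyloxy)buta-1,3-diene | COC(OC)=CC(=C)O[Si](C)(C)C | intermediate
14 | 2-[6,6-dimethoxy-4-(trimethylsilyloxy)cyclohexa-1,4-dien-1-yl]-3,5,7,8-tetramethoxy-4H-chromen-4-one | COC1(OC)C=C(O[Si](C)(C)C)CC=C1c1oc2c(OC)c(OC)cc(OC)c2c(=O)c1OC | intermediate (not isolated)
15 | 3,5,7,8-tetramethoxy-2-[2-methoxy-4-(trimethylsilyloxy)phenyl]-4H-chromen-4-one | COc1cc(O[Si](C)(C)C)ccc1-c1oc2c(OC)c(OC)cc(OC)c2c(=O)c1OC | intermediate (not isolated)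
16 | 2-(4-hydroxy-2-methoxyphenyl)-3,5,7,8-tetramethoxy-4H-chromen-4-one | COc1cc(O)ccc1-c1oc2c(OC)c(OC)cc(OC)c2c(=O)c1OC | intermediate
17 | 2-(2,4-dimethoxyphenyl)-3,5,7,8-tetramethoxy-4H-chromen-4-one | COc1ccc(-c2oc3c(OC)c(OC)cc(OC)c3c(=O)c2OC)c(OC)c1 | intermediate
18 | 5-(dichloroboranyloxy)-2-(2,4-dimethoxyphenyl)-3,7,8-trimethoxy-4H-chromen-4-one | COc1ccc(-c2oc3c(OC)c(OC)cc(OB(Cl)Cl)c3c(=O)c2OC)c(OC)c1 | intermediate (not isolated)
19 | 5-hydroxy-3,7,8,2',4'-pentamethoxyflavone, i.e. 2-(2,4-dimethoxyphenyl)-5-hydroxy-3,7,8-trimethoxy-4H-chromen-4-one | COc1ccc(-c2oc3c(OC)c(OC)cc(O)c3c(=O)c2OC)c(OC)c1 | target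

**Count and risks**

Total step count: 8. Longest linear sequence: 7 steps (steps 1, 2, 3, 4, 6, 7, 8); step 5 is a one-step side branch.

Steps most likely to fail:

1. Step 6 (proposed new method). The 3-methoxy donor and the vinylogous-ester character of the chromone may leave the alkyne too unreactive, so that the diene hydrolyses or oligomerises before it adds, or a stepwise Michael addition may stop at an open-chain adduct without ring closure. The fallback uses known flavone chemistry and gives up the cycloaddition. It sets out from 4, which is O-acylated with 2,4-dimethoxybenzoyl chloride in pyridine to the ester 3,5,6-trimethoxy-2-(methoxyacetyl)phenyl 2,4-dimethoxybenzoate F1. Baker–Venkataraman rearrangement with KOH in pyridine should then give 1-(2,4-dimethoxyphenyl)-3-(2-hydroxy-3,4,6-trimethoxyphenyl)-2-methoxypropane-1,3-dione F2. Cyclodehydration with H2SO4 in acetic acid returns to the route at 17, from which step 8 follows.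

2. Step 4. The lithiated diazo reagent or the LiOSiMe3 it releases may add in conjugate fashion to chromone C2 (ring opening) or to the newly formed activated alkyne, or the diazo compound may undergo dipolar cycloaddition with the enone. The fallback sets out from 8 and avoids organolithium and alkoxide reagents. Ramirez olefination (CBr4, PPh3, CH2Cl2, 0 °C) should give 2-(2,2-dibromoethenyl)-3,5,7,8-tetramethoxy-4H-chromen-4-one F3. Selective hydrogenolysis of the bromine trans to the chromone with Bu3SnH and Pd(PPh3)4 (zerovalent palladium) should give 2-[(Z)-2-bromoethenyl]-3,5,7,8-tetramethoxy-4H-chromen-4-one F4. Anti-elimination of HBr with Bu4NF·3H2O in DMF returns to the route at 11.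

3. Step 3. Over-oxidation to the chromone-2-carboxylic acid or stalling of the oxidation with occlusion of the substrate in precipitated selenium may occur. The fallback sets out from 7, whose vinylogously acidic 2-methyl group is condensed with N,N-dimethylformamide dimethyl acetal (DMF, 120 °C) to 2-[(E)-2-(dimethylamino)ethenyl]-3,5,7,8-tetramethoxy-4H-chromen-4-one F5. Oxidative cleavage of the enamine double bond with NaIO4 in aqueous THF returns to the route at 8.

**Further compounds**

F1 | step 6 | 3,5,6-trimethoxy-2-(methoxyacetyl)phenyl 2,4-dimethoxybenzoate | COCC(=O)c1c(OC)cc(OC)c(OC)c1OC(=O)c1ccc(OC)cc1OC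
F2 | step 6 | 1-(2,4-dimethoxyphenyl)-3-(2-hydroxy-3,4,6-trimethoxyphenyl)-2-methoxypropane-1,3-dione (racemic at C2, enolisable) | COC(C(=O)c1ccc(OC)cc1OC)C(=O)c1c(OC)cc(OC)c(OC)c1O
F3 | step 4 | 2-(2,2-dibromoethenyl)-3,5,7,8-tetramethoxy-4H-chromen-4-one | BrC(Br)=Cc1oc2c(OC)c(OC)cc(OC)c2c(=O)c1OC
F4 | step 4 | 2-[(Z)-2-bromoethenyl]-3,5,7,8-tetramethoxy-4H-chromen-4-one | Br/C=C\c1oc2c(OC)c(OC)cc(OC)c2c(=O)c1OC
F5 | step 3 | 2-[(E)-2-(dimethylamino)ethenyl]-3,5,7,8-tetramethoxy-4H-chromen-4-one | CN(C)/C=C/c1oc2c(OC)c(OC)cc(OC)c2c(=O)c1OC
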